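The readings were computed from invented constants.

No column of the earlier runs shows [D], and yet the passing of G to Q has to be reckoned with [D].

| flask | Z | D | E | remark | time |
|---|---|---|---|---|---|
| south | 20 mM | 24 mM | 1.6 mM | run made earlier |  |
| north-east | 20 mM | 24 mM | 2.2 mM | run made earlier |  |
| east | 20 mM | 24 mM | 3.5 mM | run made earlier |  |
| north-west | 40 mM | 24 mM | 1.6 mM | run made earlier |  |
| winter | 20 mM | 24.0 mM (fed, over 2.00 h) | 1.6 mM | all but D at the start; D goes in evenly over 2.00 h, the run ends at 4.0 h | 4.0 h |
| autumn | 20 mM | 24.0 mM | 1.6 mM | a single well-mixed tank run continuously and read at steady state, 4.0 h in it on average |  |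
| summer | 20 mM | 24.0 mM | 1.6 mM | a tube with plug flow, the mixed feed as stated, residence time 4.0 h | 4.0 h |
| midnight | 20 mM | 24.0 mM | 1.6 mM | everything together in a closed stirred flask, run for 4.0 h | 4.0 h |

| run | time / h | G / % | Q / % | Z / % |
|---|---|---|---|---|
| south | 0.333 | 65.7 | 26.0 | 1.4 |
| south | 1.00 | 37.6 | 61.5 | 1.1 |
| south | 2.00 | 20.5 | 78.8 | 1.7 |
| south | 3.00 | 12.2 | 88.3 | 0 |
| south | 4.00 | 7.8 | 90.5 | 0.3 |
| north-east | 0.333 | 58.0 | 36.7 | 0 |
| north-east | 1.00 | 29.5 | 68.7 | 0 |
| north-east | 2.00 | 11.9 | 87.4 | 0 |
| north-east | 3.00 | 7.1 | 93.2 | 0 |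
| north-east | 4.00 | 3.1 | 95.7 | 0.3 |
| east | 0.333 | 45.6 | 49.6 | 0 |
| east | 1.00 | 17.9 | 80.6 | 0.5 |
| east | 2.00 | 7.3 | 95.1 | 0.5 |
| east | 3.00 | 3.0 | 95.9 | 0 |
| east | 4.00 | 0.5 | 99.3 | 0.4 |
| north-west | 0.333 | 69.4 | 20.0 | 2.3 |
| north-west | 0.667 | 59.8 | 35.8 | 0.3 |
| north-west | 1.00 | 52.7 | 40.7 | 1.9 |
| north-west | 2.00 | 43.3 | 53.0 | 0.8 |
| north-west | 4.00 | 41.0 | 58.9 | 1.6 |

(readings scatter by 1 percentage point)

- a species is counted by the Z in it: one J counts as two
- amounts and yields of Q count J too
- the stated concentrations are those of everything mixed, before any reaction; amounts are the same in each set-up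
- steps thought possible: Z + E -> E + G; D + X -> E + Q; Z + Q <-> J; E + G <-> X
- the feed brings no volume worth counting
- the earlier runs were made in a closed, stirred flask
- in an amount of Q, one J counts as one Q

* the set-up with the highest amount of G at the outlet or at the end, in percent of the Z put in ("none" if the first two lie within 2 percentage points) (winter / autumn / summer / midnight / none)
* amount of G at the outlet or at the end, in percent of the Z put in, winter
* amount of G at the outlet or at the end, in percent of the Z put in, autumn
* amount of G at the outlet or at the end, in percent of the Z put in, summer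
* amount of G at the outlet or at the end, in percent of the Z put in, midnight

*What happens first?* Z turns into G: in the south run at 0.333 h, Z reads 1.4% against 65.7% for G, so what is left to watch is G passing to Q at the expense of D.

*Then how do you get [D]?* By subtraction: each Q takes one D, and at 1.00 h G and Q in south together read 99.1% of the Z, so for south I take [D] − [G] as the excess 4.00 mM, with G as the limiting reagent.

*And the rate?* If it goes as [G][D] at fixed E, it integrates in closed form and ln([D]/[G]) climbs in a straight line, whose slope I call the excess clock, read from south between 1.00 h and 4.00 h as 0.281 h⁻¹.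

*That slope comes from a closed flask, so why trust it in a tank?* I set the [G] missing from the Z of the feed equal to the rate times the mean stay of 4.0 h in the autumn tank, with [D] taken as [G] plus the excess, and this gives [G] = 5.46 mM, which lies inside the range the slope was read over, though that subtraction is carried over untested; the estimate is 27.3% of the Z.

*And the others?* Midnight and the summer tube repeat south's charge and time, so I take its reading of 7.8%, while winter's D arrives on average 1.00 h late, and running the clock back by that much from south's last reading gives, as my estimate for winter, 11.8%.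

The forecast names autumn, with 14.5% for winter, 28.5% for autumn, 8% for summer and 8% for midnight, saying “The stirred tank therefore leaves the most G”, and it stands above my winter and autumn figures.

The flask gives 12.0% in winter, 21.9% in autumn, 7.53% in summer and 7.53% at midnight, so autumn stands highest.

    Z + E → E + G (k = 170 M⁻¹ min⁻¹)
    D + X → E + Q (k = 42.0 M⁻¹ min⁻¹)
    Z + Q ⇌ J, settled at all times (K = 480 M⁻¹)
    E + G ⇌ X (K = 20.0 M⁻¹, k = 650 M⁻¹ min⁻¹)

In autumn G, Q and Z add up to 90.9% of the Z, so the subtraction fails there, and [D] reckoned from the Q at the outlet is 10.5 mM rather than 8.38 mM. With that [D] and the tank's [G], the excess clock over the mean stay yields Q of 64.8% of the Z, against the 67.5% at the outlet.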